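**Assumptions (one line each):** Lignan numbering is used (C7 = free benzylic carbinol, C8 = THF C4, C8′ = THF C3, C7′ = aryl-bearing THF C2, C9 = ring CH2, C9′ = CH2OH). (−)-Menthol (recoverable auxiliary) and the silyl chlorides are reagents and are not numbered.

## Retrosynthetic overview

1. Target ⇐ global desilylation ⇐ C7–aryl bond: catalytic aryl-zinc addition of arylboronic acid **19** (ring B) to THF-aldehyde **14**; this late fragment union sets C7.
2. **14** ⇐ tetrahydrofuran ring (the only ring constructed) by SN1 cycloetherification of triol **11**, forming C7′–O and setting C7′ trans to C8′.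
3. **11** ⇐ three-component conjugate addition–aldol: 1,3-dithiane anion (C7) + menthyloxybutenolide **8** (C8, C8′, C9, C9′) + aldehyde **5** (ring A + C7′); sets C8 and C8′.
4. Building blocks: **5** from p-cresol, **8** from furfural, **19** from catechol, each made in its own branch.
5. Ring order: temporary lactone template (from **8**, opened in step 8) → tetrahydrofuran (step 9); the benzene rings come from the starting materials.

## Route

### Branch A: ring-A aldehyde

**Step 1**
Reactants: **1** p-cresol
Product: **2** 4-hydroxybenzaldehyde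
Conditions: O2 (1 atm), CoCl2 (2 mol %), NaOH (3 equiv), MeOH, 60 °C
Reagents that add atoms: dioxygen, O=O
Why: Co-catalysed aerobic benzylic oxidation of a p-cresolate (via the quinone methide) stops at the deactivated phenolate-aldehyde.

**Step 2**
Reactants: **2** 4-hydroxybenzaldehyde
Product: **3** 3-bromo-4-hydroxybenzaldehyde
Conditions: Br2 (1.0 equiv), CHCl3, 0 °C → rt
Reagents that add atoms: bromine, BrBr
Why: Electrophilic aromatic bromination goes ortho to OH (para blocked, CHO meta-directing to the same carbon).

**Step 3**
Reactants: **3** 3-bromo-4-hydroxybenzaldehyde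
Product: **4** vanillin (4-hydroxy-3-methoxybenzaldehyde)
Conditions: NaOMe (4 equiv), CuCl (0.3 equiv), DMF–MeOH, 115 °C; acidic work-up
Reagents that add atoms: sodium methoxide, C[O-].[Na+]
Why: Cu(I)-catalysed Ullmann-type methoxylation of the aryl bromide, the classical vanillin synthesis.

**Step 4**
Reactants: **4** vanillin
Product: **5** 3-methoxy-4-(triisopropylsilyloxy)benzaldehyde
Conditions: TIPSCl, imidazole, DMF, rt
Reagents that add atoms: TIPSCl, CC(C)[Si](Cl)(C(C)C)C(C)C
Why: Phenol silylation; the aryl TIPS ether tolerates RLi at −78 °C, LiAlH4, mild acid and Et2Zn, and is removed by fluoride.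

### Branch C: chiral butenolide

**Step 5**
Reactants: **6** furfural
Product: **7** 5-hydroxy-2(5H)-furanone (racemic hemiacetal)
Conditions: O2, hν (visible), rose bengal (cat.), MeOH, rt
Reagents that add atoms: dioxygen (as singlet oxygen), O=O
Why: Dye-sensitised [4+2] photooxygenation of the furan; the endoperoxide fragments with loss of the formyl carbon as methyl formate.

**Step 6**
Reactants: **7** 5-hydroxy-2(5H)-furanone
Product: **8** (5R)-5-[(1R,2S,5R)-menthyloxy]-2(5H)-furanone
Conditions: (−)-menthol (1.1 equiv), CSA (cat.), benzene, reflux (−H2O); crystallise from petroleum ether, re-equilibrate the mother liquor with cat. acid and recycle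
Reagents that add atoms: (−)-menthol (auxiliary), C[C@@H]1CC[C@H]([C@@H](C1)O)C(C)C
Why: Acid-catalysed acetalisation; the C5 epimers interconvert under acid and the (5R) diastereomer crystallises, fixing the centre that controls all later induction.

### Three-component union and THF formation

**Step 7**
Reactants: **9** 1,3-dithiane, **8** (5R)-5-menthyloxy-2(5H)-furanone, **5** 3-methoxy-4-(triisopropylsilyloxy)benzaldehyde
Product: **10** (3S,4R,5R)-4-(1,3-dithian-2-yl)-3-{hydroxy[3-methoxy-4-(triisopropylsilyloxy)phenyl]methyl}-5-[(1R,2S,5R)-menthyloxy]dihydrofuran-2(3H)-one (mixture of carbinol epimers)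
Conditions: **9**, n-BuLi, THF, −30 °C; then **8**, THF–DMPU, −78 °C; then **5**, −78 °C; AcOH quench at −78 °C
Reagents that add atoms: none
Why: Tandem Michael–aldol reaction: the lithiodithiane adds to C4 anti to the C5 menthyloxy group (sets C8), and the lactone enolate adds to the aldehyde anti to the new C4 substituent (sets C8′); the carbinol centre is reset in step 9.

**Step 8**
Reactants: **10** conjugate addition–aldol lactone
Product: **11** (2R,3R)-2-(1,3-dithian-2-yl)-3-{hydroxy[3-methoxy-4-(triisopropylsilyloxy)phenyl]methyl}butane-1,4-diol (carbinol epimers)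
Conditions: LiAlH4, THF, 0 °C; Rochelle-salt work-up (menthol recovered)
Reagents that add atoms: none
Why: Hydride reduction of the acyl-acetal lactone gives both primary alcohols (C9′ from C=O, C9 from the acetal carbon after loss of menthoxide) without touching C8/C8′ or the dithiane.

**Step 9**
Reactants: **11** dithianyl triol
Product: **12** [(2S,3R,4R)-4-(1,3-dithian-2-yl)-2-[3-methoxy-4-(triisopropylsilyloxy)phenyl]tetrahydrofuran-3-yl]methanol
Conditions: CSA (0.2 equiv), CH2Cl2, 0 °C → rt
Reagents that add atoms: none
Why: SN1 cycloetherification: the p-siloxybenzyl cation is trapped 5-exo by the C9 hydroxyl (the C9′ OH could only give an oxetane), and reversible closure places the aryl trans to the C3 CH2OH, so both carbinol epimers converge on (2S). The trans C8/C8′ relationship of the lactone becomes the required 3,4-cis relationship on the new ring.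

**Step 10**
Reactants: **12** THF-methanol
Product: **13** tert-butyl{[(2S,3R,4R)-4-(1,3-dithian-2-yl)-2-[3-methoxy-4-(triisopropylsilyloxy)phenyl]tetrahydrofuran-3-yl]methoxy}dimethylsilane
Conditions: TBSCl, imidazole, DMF, rt
Reagents that add atoms: TBSCl, CC(C)(C)[Si](C)(C)Cl
Why: Silylation of the primary alcohol prevents lactol formation and alkoxide-directed addition in step 16, and enlarges the C8′ substituent for Felkin control.

**Step 11**
Reactants: **13** TBS ether
Product: **14** (3R,4R,5S)-4-{[(tert-butyldimethylsilyl)oxy]methyl}-5-[3-methoxy-4-(triisopropylsilyloxy)phenyl]tetrahydrofuran-3-carbaldehyde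
Conditions: MeI (excess), CaCO3, MeCN–H2O (9:1), 45 °C; use crude, cold
Reagents that add atoms: water, O
Why: Alkylative dithiane hydrolysis under neutral buffered conditions unmasks the aldehyde without epimerising the cis α-centre or opening the ring by β-alkoxy elimination.

### Branch B: ring-B boronic acid

**Step 12**
Reactants: **15** catechol
Product: **16** guaiacol (2-methoxyphenol)
Conditions: MeI (1.0 equiv), K2CO3 (1.0 equiv), acetone, reflux; separate from catechol and veratrole by extraction and distillation
Reagents that add atoms: iodomethane, CI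
Why: Williamson mono-O-methylation; the monoether is less acidic than catechol, so stoichiometric base favours mono-alkylation.

**Step 13**
Reactants: **16** guaiacol
Product: **17** 4-bromo-2-methoxyphenol
Conditions: Bu4NBr3 (1.0 equiv), CH2Cl2–MeOH, rt
Reagents that add atoms: tetrabutylammonium tribromide (Bu4N+ Br3−, drawn as the bromide–bromine adduct), CCCC[N+](CCCC)(CCCC)CCCC.[Br-].BrBr
Why: Electrophilic aromatic bromination with a mild, stoichiometric Br3− source goes para to the free OH (the strongest director), giving the 4-hydroxy-3-methoxyphenyl substitution pattern without over-bromination.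

**Step 14**
Reactants: **17** 4-bromo-2-methoxyphenol
Product: **18** (4-bromo-2-methoxyphenoxy)triisopropylsilane
Conditions: TIPSCl, imidazole, DMF, rt
Reagents that add atoms: TIPSCl, CC(C)[Si](Cl)(C(C)C)C(C)C
Why: Phenol silylation ahead of metalation.

**Step 15**
Reactants: **18** aryl bromide
Product: **19** [3-methoxy-4-(triisopropylsilyloxy)phenyl]boronic acid
Conditions: n-BuLi, THF, −78 °C; B(OiPr)3; then 1 M HCl, 0 °C
Reagents that add atoms: triisopropyl borate, CC(C)OB(OC(C)C)OC(C)C; water, O
Why: Br/Li exchange and borylation give a bench-stable aryl donor suitable for B→Zn exchange.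

### Late fragment coupling and deprotection

**Step 16**
Reactants: **19** arylboronic acid (2.2 equiv), **14** THF-aldehyde
Product: **20** (R)-[(3R,4R,5S)-4-{[(tert-butyldimethylsilyl)oxy]methyl}-5-[3-methoxy-4-(triisopropylsilyloxy)phenyl]tetrahydrofuran-3-yl][3-methoxy-4-(triisopropylsilyloxy)phenyl]methanol
Conditions: **19**, Et2Zn (6.5 equiv), toluene, 60 °C, 12 h; cool, (−)-MIB (10 mol %), then **14**, toluene, −10 → 0 °C; aq. NH4Cl
Reagents that add atoms: none
Why: B→Zn exchange gives a non-basic ArZnEt, and amino-alcohol-catalysed aryl transfer to the aldehyde Si face sets C7 as R. Substrate and catalyst are matched: Felkin–Anh attack (anti to the C8′ branch, past the α-H) and the Si-face preference of (−)-MIB select the same face.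

**Step 17**
Reactants: **20** tris-silyl ether
Product: **21** target
Conditions: TBAF (3.5 equiv), AcOH (3.5 equiv), THF, 0 °C → rt; pH 7 buffer work-up
Reagents that add atoms: none
Why: Buffered fluoride desilylation removes both aryl TIPS ethers and the TBS ether without acid (which would close the second ring to a furofuran) and without hydrogenolysis of the benzylic C–O bonds.

Stereocentres: C8 and C8′ are set in step 7 (auxiliary control), C7′ in step 9 (thermodynamic trans closure), and C7 in step 16. None is adjacent to an enolisable carbonyl afterwards except C8 in aldehyde **14**, which is used crude and cold.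

## Compound list

1 | p-cresol | Cc1ccc(O)cc1 | starting material
2 | 4-hydroxybenzaldehyde | O=Cc1ccc(O)cc1 | intermediate
3 | 3-bromo-4-hydroxybenzaldehyde | O=Cc1ccc(O)c(Br)c1 | intermediate
4 | vanillin | COc1cc(C=O)ccc1O | intermediate
5 | 3-methoxy-4-(triisopropylsilyloxy)benzaldehyde | COc1cc(C=O)ccc1O[Si](C(C)C)(C(C)C)C(C)C | intermediate
6 | furfural | O=Cc1ccco1 | starting material
7 | 5-hydroxy-2(5H)-furanone (racemic) | O=C1OC(O)C=C1 | intermediate
8 | (5R)-5-[(1R,2S,5R)-menthyloxy]-2(5H)-furanone | O=C1O[C@@H](O[C@@H]2C[C@H](C)CC[C@H]2C(C)C)C=C1 | intermediate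
9 | 1,3-dithiane | C1CSCSC1 | starting material
10 | (3S,4R,5R) conjugate addition–aldol lactone, carbinol epimers | O=C1O[C@@H](O[C@@H]2C[C@H](C)CC[C@H]2C(C)C)[C@H](C2SCCCS2)[C@H]1C(O)c1ccc(O[Si](C(C)C)(C(C)C)C(C)C)c(OC)c1 | intermediate
11 | (2R,3R) dithianyl triol, carbinol epimers | OC[C@H](C1SCCCS1)[C@@H](C(O)c1ccc(O[Si](C(C)C)(C(C)C)C(C)C)c(OC)c1)CO | intermediate
12 | (2S,3R,4R) 2-aryl-4-dithianyl-THF-3-methanol | COc1cc([C@H]2OC[C@H](C3SCCCS3)[C@@H]2CO)ccc1O[Si](C(C)C)(C(C)C)C(C)C | intermediate
13 | TBS ether of 12 | COc1cc([C@H]2OC[C@H](C3SCCCS3)[C@@H]2CO[Si](C)(C)C(C)(C)C)ccc1O[Si](C(C)C)(C(C)C)C(C)C | intermediate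
14 | (3R,4R,5S) THF-3-carbaldehyde | COc1cc([C@H]2OC[C@H](C=O)[C@@H]2CO[Si](C)(C)C(C)(C)C)ccc1O[Si](C(C)C)(C(C)C)C(C)C | intermediate
15 | catechol | Oc1ccccc1O | starting material
16 | guaiacol | COc1ccccc1O | intermediate
17 | 4-bromo-2-methoxyphenol | COc1cc(Br)ccc1O | intermediate
18 | (4-bromo-2-methoxyphenoxy)triisopropylsilane | COc1cc(Br)ccc1O[Si](C(C)C)(C(C)C)C(C)C | intermediate
19 | [3-methoxy-4-(triisopropylsilyloxy)phenyl]boronic acid | COc1cc(B(O)O)ccc1O[Si](C(C)C)(C(C)C)C(C)C | intermediate
20 | tris-silylated derivative of the target | COc1cc([C@H]2OC[C@H]([C@@H](O)c3ccc(O[Si](C(C)C)(C(C)C)C(C)C)c(OC)c3)[C@@H]2CO[Si](C)(C)C(C)(C)C)ccc1O[Si](C(C)C)(C(C)C)C(C)C | intermediate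
21 | 4-[(2S,3R,4R)-4-[(R)-hydroxy(4-hydroxy-3-methoxyphenyl)methyl]-3-(hydroxymethyl)tetrahydrofuran-2-yl]-2-methoxyphenol | COc1cc([C@H]2OC[C@H]([C@@H](O)c3ccc(O)c(OC)c3)[C@@H]2CO)ccc1O | target

## Summary

**Total steps:** 17.
**Longest linear sequence:** 11 (steps 1–4, 7–11, 16, 17, from p-cresol). The butenolide branch (steps 5–6) and the boronic acid branch (steps 12–15) run in parallel.

**Three steps most likely to fail**

1. **Step 7 (three-component union).** Unsubstituted lithiodithiane may add 1,2 to the lactone, or the aldolate may revert. Fallback: a stepwise, auxiliary-free route. Rh/chiral-diene-catalysed asymmetric conjugate addition of a vinylboron reagent to plain 2(5H)-furanone, then a separate LDA aldol with **5**; the vinyl group is later cleaved (OsO4/NaIO4) to the C7 aldehyde in place of dithiane hydrolysis.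
2. **Step 9 (cationic THF closure).** The p-siloxyaryl cation may form sluggishly, eliminate to a styrene, or be intercepted by dithiane sulfur. Fallback: change the activation mode. Desilylate the ring-A phenol of **11** and close the ring through the p-quinone methide under near-neutral conditions, then silylate the phenol and primary OH together in step 10.
3. **Step 16 (aryl transfer to the cis-aldehyde).** Risks are epimerisation or retro-oxa-Michael opening of **14**, competing ethyl transfer, and insufficient C7 selectivity. Fallback: make the C7–aryl bond in step 7 instead, using the 2-aryl-1,3-dithiane of the ring-B aldehyde as the nucleophile, so **14** is never formed. The resulting C7 aryl ketone is then reduced with (S)-Me-CBS/BH3 or a hydroxyl-directed hydride; this must override the ketone's intrinsic Felkin preference for 7S.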